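# Proposed synthesis of niruriflavone by annulation of ring A onto a pyranone

Remark on the chemistry: the target is taken as the free sulfonic acid as drawn, without counter-ion; every compound of the route is achiral, so no stereodescriptor is needed.

## Analysis of the target

Niruriflavone (12) is a flavone, a 4H-chromen-4-one whose pyranone ring C carries a 4-methoxyphenyl group (ring B) at C2 and is fused through C4a and C8a to the benzo ring A. Ring A is a phloroglucinol-type ring: hydroxyls at C5 and C7, the sulfonic acid at C6 between them, one hydrogen at C8, and O1 on C8a as the third oxygen. There is no stereocentre, so the whole problem is one of position. C6 and C8 each lie between two oxygen-bearing carbons and are almost equivalent electronically, so any electrophilic introduction of sulfur into a finished flavone has to choose between them. The aryl sulfonic acid is strongly acidic, water-soluble, hard to chromatograph and open to protodesulfonation in hot acid, so it should appear last. The free phenols make ring A oxidisable, the 4'-methyl ether forbids Lewis-acid ether cleavage, and the pyranone can be opened by hot alkali. The strategy rests on one feature: C6 sits between C5 and C7, both of which are carbonyl carbons in the keto tautomer of ring A. C5 can therefore come from an ester on C4a, C7 from a second ester, C6 from a sulfur-bearing methylene joining them, and C8 from a methyl group on C8a. Rings B and C, with O1, C2, C3, C4, C4a and C8a, can then be a preformed 2-methyl-4-pyranone-3-carboxylate (5), and sulfur can only end up at C6.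

## Retrosynthetic reasoning

**12 to 11.** The three S–O bonds are removed first. A sulfonic acid would consume base and make every intermediate water-soluble, so it cannot be carried through a carbanion-based ring synthesis. Divalent sulfur is neutral, survives strong base and acidifies the carbon that bears it. The forward step must raise the thiol to the sulfonic acid without attacking ring A, which is plausible because sulfur is by far the most easily oxidised atom of 11.

**11 to 10.** The S–H is masked as a 2-(trimethylsilyl)ethyl sulfide. This group has no hydrogen acidic enough to compete in the base step, resists amide and alkoxide, and leaves by fluoride-triggered fragmentation, which spares the methyl ether and the pyranone. A benzyl-type group would need strong acid or dissolving metal, and hydrogenolysis is excluded by sulfur itself.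

**10 to 5 and 8 (through 9).** Ring A is opened at C7–C8 and at C5–C6. Each of these bonds joins a carbon that must end up oxygenated (C7, C5) to a carbon that can be a carbanion: C8 as the lateral methyl group of the pyranone, C6 as a methylene between a carbonyl group and sulfur. The cut leaves rings B and C untouched in 5, with O1 already in place, and puts the C6–C7 unit with its sulfur into the two-carbon ester 8. The gain is that every position of ring A is fixed by connectivity. Sulfur is bonded to the carbon that links the two carbonyl carbons, so it can only appear between the 5- and 7-hydroxyls, and C8 can only be the former methyl carbon. No phenol needs protection, because the hydroxyls are formed in the step that makes the ring. The forward reaction has to achieve two acylations in one flask: an intermolecular Claisen condensation to the open-chain keto sulfide 9, then ring closure of 9 from C6 onto the ester on C4a and aromatisation.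

**8 to 6 and 7.** The S–CH2 bond is cut. The forward reaction is alkylation of a thiol with an α-bromo ester, with nothing to control.

**5 to 4.** The ring O–C bond of the pyranone that becomes O1–C2 of the flavone is cut, which gives an open-chain enol–ynone. Compound 4 already has the oxidation level of the pyranone, so the ring closes by isomerisation alone, with no dehydration or oxidation. The forward step must close the six-membered ring through the ketone enol oxygen and not a five-membered one.

**4 to 1 and 2 (through 3).** The C–C bond between the central carbon of β-keto ester 2 and the ynone carbonyl is cut. The forward reaction is C-acylation of 2 with acid chloride 3, made from acid 1. One cheap reagent thereby places the ester (future C5) and the methyl group (future C8) on neighbouring carbons of the later pyranone. The forward step must acylate on carbon and not on oxygen.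

## Alternatives that were turned down

**Alternative 1:** Ring A would be made as in biosynthesis.
- Disconnection: the bond from the future C4a to the ester carbon, which becomes C5 or C8a (the two are equivalent until ring C exists).
- Forward key step: Mg(OMe)2 in methanol opens a 4-hydroxy-2-pyranone to a 3,5,7-triketo ester carrying the 4-methoxycinnamoyl end. Its C6 carbanion attacks the ester carbon and gives (2E)-3-(4-methoxyphenyl)-1-(2,4,6-trihydroxyphenyl)prop-2-en-1-one A1.
- For it: mild alkoxide conditions, a magnesium template that holds the chain folded, a well-precedented ring formation, and a known oxidative closure of the chalcone to 5,7-dihydroxy-2-(4-methoxyphenyl)-4H-chromen-4-one A2. On mildness and precedent it is stronger than the chosen key step.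
- Against it: the polycarbonyl chain can also close by aldol condensation to a resorcylic ester or relactonise. More seriously, A1 contains no sulfur and its ring A is symmetric. The carbons that become C6 and C8 differ only after ring C is closed, and sulfur must then be put into A2 by electrophilic substitution, which does not reliably distinguish C6 from C8 and is reversible. The acylphloroglucinol core of A1 can also be bought, so the key step builds nothing scarce.
- Comparison: the step count would be similar, but the one hard question of the target is left open. The chosen strategy answers it in the ring-forming step.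

**Alternative 2:** Ring C would be closed at C2=C3.
- Disconnection: the C2=C3 double bond, back to an acylphosphorane on ring A (ylide carbon = C3) with an ortho 4-methoxybenzoate ester (ester carbon = C2).
- Forward key step: on heating, the ylide attacks the ester carbonyl and loss of the phosphine oxide gives 5,7-bis(benzyloxy)-2-(4-methoxyphenyl)-4H-chromen-4-one A3.
- For it: the intramolecular ester Wittig closure to chromones is known chemistry, runs under neutral thermal conditions and avoids a 1,3-diketone. Its key step is better precedented than the chosen one.
- Against it: A3 again lacks sulfur, and in 5,7-dialkoxyflavones electrophiles prefer C8. The benzyl ethers must be removed by hydrogenolysis before sulfur arrives, or by Lewis acids that endanger the 4'-methyl ether. The precursor needs selective protection of three phenols, α-halogenation of a very electron-rich acetophenone against nuclear halogenation, and phosphonium salt and ylide formation.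
- Comparison: about five steps precede the key step and at least three follow it. The chosen route has six steps in all, needs no oxygen protecting group and fixes sulfur at C6 by connectivity.

**Alternative 3:** Ring C would be assembled from three components.
- Disconnection: C4a–C4, C4–C3 and O1–C2, back to 2,2-dimethylpropyl 2,6-bis(benzyloxy)-4-hydroxy-3-iodobenzene-1-sulfonate A5, carbon monoxide A7 (as C4) and 1-ethynyl-4-methoxybenzene A6.
- Forward key step: with PdCl2(PPh3)2 in Et2NH, zerovalent palladium inserts into the C–I bond, A7 inserts, the acyl group couples with the alkyne, and the amine mediates 6-endo closure of the ortho-hydroxyaryl ynone. The product is neopentyl 5,7-bis(benzyloxy)-2-(4-methoxyphenyl)-4-oxo-4H-chromene-6-sulfonate A4.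
- For it: it is the most convergent option, the annulation type is known, and sulfur is already at its final oxidation level and position, so no oxidation is needed beside free phenols. On these points it is stronger than the chosen strategy.
- Against it: the positional problem is moved, not solved. In A5 three phloroglucinol oxygens must be told apart, and sulfonate and iodine must be placed at two specific nucleophilic carbons of an arene more symmetric than the flavone. The C–I bond lies between two oxygen substituents on an electron-rich ring, so oxidative addition is slow; coupling without A7 would give a benzofuran and 5-exo closure an aurone. A neopentyl sulfonate ester leaves only under forcing nucleophilic conditions, and two benzyl ethers remain to be removed.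
- Comparison: about ten steps are needed. The chosen route is shorter, has no oxygen protecting group and places sulfur by construction.

Key step: step 4

## Route

Step 1
Reactants: 1 3-(4-methoxyphenyl)prop-2-ynoic acid; 2 ethyl 3-oxobutanoate (ethyl acetoacetate)
Product: 4 ethyl 2-acetyl-5-(4-methoxyphenyl)-3-oxopent-4-ynoate, via 3-(4-methoxyphenyl)prop-2-ynoyl chloride 3 (not isolated)
Conditions: (COCl)2, DMF (cat.), CH2Cl2, 0 → 25 °C, concentrate; then 2, MgCl2, pyridine, CH2Cl2, 0 → 25 °C; 1 M HCl
Reagents that add atoms: oxalyl chloride, O=C(Cl)C(=O)Cl (gives the chlorine of 3; none of its atoms remain in 4)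
Why: Vilsmeier-type activation converts 1 into acid chloride 3; soft enolisation of 2 with MgCl2 and pyridine gives a chelated magnesium enolate that is acylated on carbon, since the chelate shields oxygen and the tricarbonyl product is held as a stable magnesium chelate (C-acylation of a β-keto ester). Any cyclisation of 4 to 5 at this stage would be harmless.

Step 2
Reactants: 4 ethyl 2-acetyl-5-(4-methoxyphenyl)-3-oxopent-4-ynoate
Product: 5 ethyl 6-(4-methoxyphenyl)-2-methyl-4-oxo-4H-pyran-3-carboxylate
Conditions: CF3SO3H (0.2 equiv), CH2Cl2, 0 → 25 °C
Reagents that add atoms: none
Why: Acid-catalysed 6-endo-dig oxa-Michael cycloisomerisation: the enolised acetyl oxygen adds to the β-carbon of the activated ynone, where the 4-methoxyphenyl group stabilises positive charge, so the six-membered pyranone should be preferred over 5-exo closure to a furanone. The ester carbonyl oxygen is a much weaker nucleophile than the enol, so the methyl group ends at C2 and the ester at C3.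

Step 3
Reactants: 6 2-(trimethylsilyl)ethane-1-thiol; 7 methyl bromoacetate
Product: 8 methyl 2-{[2-(trimethylsilyl)ethyl]sulfanyl}acetate
Conditions: Et3N, CH2Cl2, 0 → 25 °C
Reagents that add atoms: none
Why: SN2 S-alkylation of the thiolate by an α-bromo ester; the soft thiolate reacts at the CH2Br carbon and leaves the ester alone.

Step 4
Reactants: 5 ethyl 6-(4-methoxyphenyl)-2-methyl-4-oxo-4H-pyran-3-carboxylate; 8 methyl 2-{[2-(trimethylsilyl)ethyl]sulfanyl}acetate
Product: 10 5,7-dihydroxy-2-(4-methoxyphenyl)-6-{[2-(trimethylsilyl)ethyl]sulfanyl}-4H-chromen-4-one, via open-chain β-keto sulfide 9 (not isolated)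
Conditions: LiN(SiMe3)2 (4.5 equiv), THF, −78 °C, 5 added; then 8 (1.5 equiv), −78 → 25 °C; then 50 °C; 1 M HCl
Reagents that add atoms: none
Why: Proposed new method: LiN(SiMe3)2 removes a proton from the 2-methyl group of 5, its only acidic C–H, to give an extended lithium dienolate whose exocyclic carbon (future C8) adds to the methyl ester of 8; loss of methoxide forms C8–C7 and gives 9 as its enolate. Deprotonation of 9 at C8 is fastest but unproductive, since closure from C8 would make a four-membered ring; with amide in excess the sulfur-stabilised C6 carbanion (dianion or transposed enolate) forms reversibly and attacks the neighbouring C3 ester carbonyl in a 6-(enolendo)-exo-trig Dieckmann closure, a favoured mode, forming C6–C5 and ring A. Loss of ethoxide and enolisation of the cyclic β-diketone give the aromatic 5,7-diolate, an irreversible step that drains all earlier equilibria. The closest known reactions are the tandem Claisen–Dieckmann annulation of lithiated ortho-toluates with esters to naphthalene-1,3-diols and the lateral lithiation–acylation of 2-methyl-4-pyranones; new is their combination on a 3-alkoxycarbonyl-2-methyl-4-pyranone to build the benzo ring of a chromone. No stereocentre is formed. The selectivity needed is cross- over self-condensation: 5 is fully converted into its anion before 8 is added, so no neutral pyranone remains as an electrophile, and HN(SiMe3)2 is close enough in acidity to 8 that enolisation of 8 stays reversible and free ester remains available. Regiochemistry needs no control: should the enolate of 8 acylate first on the C3 ester, the methyl carbanion then closes onto the methyl ester and the same 10 results, with sulfur between the two hydroxyls in either order.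

Step 5
Reactants: 10 5,7-dihydroxy-2-(4-methoxyphenyl)-6-{[2-(trimethylsilyl)ethyl]sulfanyl}-4H-chromen-4-one
Product: 11 5,7-dihydroxy-2-(4-methoxyphenyl)-6-sulfanyl-4H-chromen-4-one
Conditions: Bu4NF (5 equiv), THF, Ar, 25 → 60 °C; then AcOH, 1 M HCl
Reagents that add atoms: none
Why: Fluoride attacks silicon and the β-silylethyl sulfide fragments to ethene, Me3SiF and the arenethiolate (fluoride-induced β-elimination of a 2-(trimethylsilyl)ethyl sulfide); methyl ether and pyranone are inert and the excess of fluoride covers the phenol protons. Air is excluded to limit disulfide formation, although a disulfide would be oxidised to the same product in step 6.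

Step 6
Reactants: 11 5,7-dihydroxy-2-(4-methoxyphenyl)-6-sulfanyl-4H-chromen-4-one
Product: 12 niruriflavone, 5,7-dihydroxy-2-(4-methoxyphenyl)-4-oxo-4H-chromene-6-sulfonic acid
Conditions: 30% H2O2 (6 equiv), HCO2H, 0 → 25 °C; evaporation below 30 °C
Reagents that add atoms: hydrogen peroxide, OO (its oxygen is delivered through performic acid, O=COO, formed in the flask)
Why: Peracid oxidation of a thiol to a sulfonic acid through the sulfenic and sulfinic acids (any disulfide passes through thiosulfinate and thiosulfonate to the same acid). Sulfur is far more nucleophilic than the carbonyl-deactivated, hydrogen-bonded ring A, and the C2=C3 bond is too electron-poor to be epoxidised.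

## Compound list

1 | 3-(4-methoxyphenyl)prop-2-ynoic acid | COc1ccc(C#CC(=O)O)cc1 | starting material
2 | ethyl 3-oxobutanoate (ethyl acetoacetate) | CCOC(=O)CC(C)=O | starting material
3 | 3-(4-methoxyphenyl)prop-2-ynoyl chloride | COc1ccc(C#CC(=O)Cl)cc1 | intermediate
4 | ethyl 2-acetyl-5-(4-methoxyphenyl)-3-oxopent-4-ynoate | CCOC(=O)C(C(C)=O)C(=O)C#Cc1ccc(OC)cc1 | intermediate
5 | ethyl 6-(4-methoxyphenyl)-2-methyl-4-oxo-4H-pyran-3-carboxylate | CCOC(=O)c1c(C)oc(cc1=O)-c1ccc(OC)cc1 | intermediate
6 | 2-(trimethylsilyl)ethane-1-thiol | C[Si](C)(C)CCS | starting material
7 | methyl bromoacetate | COC(=O)CBr | starting material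
8 | methyl 2-{[2-(trimethylsilyl)ethyl]sulfanyl}acetate | COC(=O)CSCC[Si](C)(C)C | intermediate
9 | ethyl 6-(4-methoxyphenyl)-4-oxo-2-(2-oxo-3-{[2-(trimethylsilyl)ethyl]sulfanyl}propyl)-4H-pyran-3-carboxylate | CCOC(=O)c1c(CC(=O)CSCC[Si](C)(C)C)oc(cc1=O)-c1ccc(OC)cc1 | intermediate
10 | 5,7-dihydroxy-2-(4-methoxyphenyl)-6-{[2-(trimethylsilyl)ethyl]sulfanyl}-4H-chromen-4-one | COc1ccc(-c2cc(=O)c3c(O)c(SCC[Si](C)(C)C)c(O)cc3o2)cc1 | intermediate
11 | 5,7-dihydroxy-2-(4-methoxyphenyl)-6-sulfanyl-4H-chromen-4-one | COc1ccc(-c2cc(=O)c3c(O)c(S)c(O)cc3o2)cc1 | intermediate
12 | niruriflavone, 5,7-dihydroxy-2-(4-methoxyphenyl)-4-oxo-4H-chromene-6-sulfonic acid | COc1ccc(-c2cc(=O)c3c(O)c(S(=O)(=O)O)c(O)cc3o2)cc1 | target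

## Step count and risk

Total step count: 6. Longest linear sequence: 5 steps (steps 1, 2, 4, 5, 6, from acid 1); step 3 is a one-step side branch.

**Step 4 (key step, the one new method).**
- What may go wrong: ester 8 may be enolised and self-condense faster than it is attacked by the stabilised, weakly nucleophilic dienolate of 5. The sequence may also stop at the enolate of 9, because the second deprotonation at C6 is unfavourable with a silylamide base. Prolonged warming with the released alkoxides may open the pyranone ring.
- Fallback (known chemistry only; the annulation is given up): ring A is taken from a purchased flavone and sulfur is brought in with thiol 6. It sets out from 6 and comes back at 10.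
 - Purchased 5,7-dihydroxy-2-(4-methoxyphenyl)-4H-chromen-4-one (acacetin) F1 would be etherified at the non-chelated 7-hydroxyl (MOMCl, iPr2NEt, CH2Cl2) to 5-hydroxy-7-(methoxymethoxy)-2-(4-methoxyphenyl)-4H-chromen-4-one F2.
 - Iodination with [BnNMe3][ICl2] and CaCO3 in CH2Cl2–MeOH should give 5-hydroxy-6-iodo-7-(methoxymethoxy)-2-(4-methoxyphenyl)-4H-chromen-4-one F3. This reagent is known to substitute 5-hydroxy-7-alkoxyflavones ortho to the free, chelated 5-hydroxyl.
 - C–S cross-coupling of F3 with 6 (Pd2(dba)3, Xantphos, iPr2NEt, 1,4-dioxane, 100 °C) should give 5-hydroxy-7-(methoxymethoxy)-2-(4-methoxyphenyl)-6-{[2-(trimethylsilyl)ethyl]sulfanyl}-4H-chromen-4-one F4.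
 - HCl in MeOH would remove the acetal and give 10.
 - The price is four steps for one, and a sulfur position that rests on reagent selectivity between C6 and C8; it would have to be proved, for example by long-range C–H correlation.

**Step 6.**
- What may go wrong: the electrophilic peracid may oxidise the phloroglucinol-type ring A (hydroxylation at C8, quinone formation) while it oxidises sulfur. Oxidation may stop at the disulfide or thiosulfonate stage, and the product may lose the sulfonic acid by protodesulfonation if the acidic solution is concentrated warm.
- Fallback: ring A and sulfur are deactivated as acetates before oxidation. It sets out from 11 and comes back at 12.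
 - Ac2O and pyridine should give S-[5,7-bis(acetyloxy)-2-(4-methoxyphenyl)-4-oxo-4H-chromen-6-yl] ethanethioate F5.
 - H2O2 in AcOH oxidises the thioester directly to 5,7-bis(acetyloxy)-2-(4-methoxyphenyl)-4-oxo-4H-chromene-6-sulfonic acid F6, with the ring protected against the oxidant.
 - K2CO3 in MeOH, then an acidic ion-exchange resin, would remove the acetates and give 12.

**Step 5.**
- What may go wrong: Bu4NF deprotonates the phenols, so the thiolate has to leave from an anionic, electron-rich ring and the fragmentation may be slow or incomplete. The thiolate formed is easily oxidised by air to the disulfide.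
- Fallback: sulfur is oxidised before it is unmasked, so that the leaving group is a sulfinate. It sets out from 10 and comes back at 12, bypassing 11.
 - mCPBA (2.2 equiv, CH2Cl2, 0 °C) should oxidise the sulfide chemoselectively to 5,7-dihydroxy-2-(4-methoxyphenyl)-6-{[2-(trimethylsilyl)ethyl]sulfonyl}-4H-chromen-4-one F7.
 - Bu4NF in THF would fragment the silylethyl sulfone to 5,7-dihydroxy-2-(4-methoxyphenyl)-4-oxo-4H-chromene-6-sulfinic acid F8.
 - Aqueous H2O2 near neutral pH would oxidise the sulfinate to 12.

**Step 1.**
- What may go wrong: pyridine or chloride may add to the activated triple bond of 3, and the enolate may be acylated on oxygen. An adduct at the β-carbon could still close to 5 by addition–elimination, but material would be lost.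
- Fallback: the order of bond formation is changed so that no alkynoyl chloride meets an amine. It sets out from 1 and comes back at 4.
 - Amide coupling of 1 (MeNHOMe·HCl, EDC·HCl, iPr2NEt, CH2Cl2) would give N-methoxy-3-(4-methoxyphenyl)-N-methylprop-2-ynamide F9.
 - Acylation of the lithium enolate of ethyl acetate (LiN(iPr)2, EtOAc, THF, −78 °C) with F9 would give ethyl 5-(4-methoxyphenyl)-3-oxopent-4-ynoate F10.
 - C-acetylation of F10 (AcCl, MgCl2, pyridine, CH2Cl2) would give 4.

## Further compounds

F1 | step 4 | 5,7-dihydroxy-2-(4-methoxyphenyl)-4H-chromen-4-one (acacetin, purchased) | COc1ccc(-c2cc(=O)c3c(O)cc(O)cc3o2)cc1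
F2 | step 4 | 5-hydroxy-7-(methoxymethoxy)-2-(4-methoxyphenyl)-4H-chromen-4-one | COc1ccc(-c2cc(=O)c3c(O)cc(OCOC)cc3o2)cc1
F3 | step 4 | 5-hydroxy-6-iodo-7-(methoxymethoxy)-2-(4-methoxyphenyl)-4H-chromen-4-one | COc1ccc(-c2cc(=O)c3c(O)c(I)c(OCOC)cc3o2)cc1
F4 | step 4 | 5-hydroxy-7-(methoxymethoxy)-2-(4-methoxyphenyl)-6-{[2-(trimethylsilyl)ethyl]sulfanyl}-4H-chromen-4-one | COc1ccc(-c2cc(=O)c3c(O)c(SCC[Si](C)(C)C)c(OCOC)cc3o2)cc1
F5 | step 6 | S-[5,7-bis(acetyloxy)-2-(4-methoxyphenyl)-4-oxo-4H-chromen-6-yl] ethanethioate | COc1ccc(-c2cc(=O)c3c(OC(C)=O)c(SC(C)=O)c(OC(C)=O)cc3o2)cc1
F6 | step 6 | 5,7-bis(acetyloxy)-2-(4-methoxyphenyl)-4-oxo-4H-chromene-6-sulfonic acid | COc1ccc(-c2cc(=O)c3c(OC(C)=O)c(S(=O)(=O)O)c(OC(C)=O)cc3o2)cc1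
F7 | step 5 | 5,7-dihydroxy-2-(4-methoxyphenyl)-6-{[2-(trimethylsilyl)ethyl]sulfonyl}-4H-chromen-4-one | COc1ccc(-c2cc(=O)c3c(O)c(S(=O)(=O)CC[Si](C)(C)C)c(O)cc3o2)cc1
F8 | step 5 | 5,7-dihydroxy-2-(4-methoxyphenyl)-4-oxo-4H-chromene-6-sulfinic acid | COc1ccc(-c2cc(=O)c3c(O)c(S(=O)O)c(O)cc3o2)cc1
F9 | step 1 | N-methoxy-3-(4-methoxyphenyl)-N-methylprop-2-ynamide | COc1ccc(C#CC(=O)N(C)OC)cc1
F10 | step 1 | ethyl 5-(4-methoxyphenyl)-3-oxopent-4-ynoate | CCOC(=O)CC(=O)C#Cc1ccc(OC)cc1
A1 | alternative 1 | (2E)-3-(4-methoxyphenyl)-1-(2,4,6-trihydroxyphenyl)prop-2-en-1-one | COc1ccc(/C=C/C(=O)c2c(O)cc(O)cc2O)cc1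
A2 | alternative 1 | 5,7-dihydroxy-2-(4-methoxyphenyl)-4H-chromen-4-one | COc1ccc(-c2cc(=O)c3c(O)cc(O)cc3o2)cc1
A3 | alternative 2 | 5,7-bis(benzyloxy)-2-(4-methoxyphenyl)-4H-chromen-4-one | COc1ccc(-c2cc(=O)c3c(OCc4ccccc4)cc(OCc4ccccc4)cc3o2)cc1
A4 | alternative 3 | neopentyl 5,7-bis(benzyloxy)-2-(4-methoxyphenyl)-4-oxo-4H-chromene-6-sulfonate | COc1ccc(-c2cc(=O)c3c(OCc4ccccc4)c(S(=O)(=O)OCC(C)(C)C)c(OCc4ccccc4)cc3o2)cc1
A5 | alternative 3 | 2,2-dimethylpropyl 2,6-bis(benzyloxy)-4-hydroxy-3-iodobenzene-1-sulfonate | CC(C)(C)COS(=O)(=O)c1c(OCc2ccccc2)cc(O)c(I)c1OCc1ccccc1
A6 | alternative 3 | 1-ethynyl-4-methoxybenzene | COc1ccc(C#C)cc1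
A7 | alternative 3 | carbon monoxide | [C-]#[O+]
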